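## The problem

Target 13 is a flavone. Ring A, a phloroglucinol-type benzene ring, is fused through C4a–C8a to the pyran-4-one ring C, and ring B is attached to C2 through the C2–C1' bond. There is no stereocentre, so the task is purely one of regiochemistry and of telling six oxygen substituents apart. Four contiguous methyl ethers occupy C2'–C5' of ring B and a fifth sits at C7. The C5 oxygen must end as a free phenol, although it is meta to the C7 oxygen on the same ring and chemically very similar to it. The groups at risk are the aryl methyl ethers next to carbonyl groups (cleaved by strong Lewis or protic acids), the pyranone (opened by hydroxide at C2) and the two electron-rich rings (open to electrophilic substitution and oxidation). The classical closures of ring C run through a 1,3-diketone and need strong base followed by strong acid. A gentler closure is possible because the C2=C3 double bond lies between the ketone carbon C4 and a carbon, C2, that already carries O1 and C1'. Read backwards, C2 is the carbonyl carbon of a ring B benzoate esterified to the ring A phenol oxygen O1, and C3 is the carbon alpha to C4, where a phosphorus ylide can be placed.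

## Retrosynthesis

Target 13 is first traced back to its C5 benzyl ether 12. A benzyl group is the one ether that can be removed at the end without touching the five methyl ethers, so it marks the C5 oxygen as different from the C7 oxygen throughout. The forward reaction only has to cleave an aryl benzyl ether by hydrogenolysis.

In 12 the C2=C3 bond is cut, which opens ring C and leads to the acylphosphorane 11. In 11 the ylide carbon (C3) sits alpha to the C4 ketone, and the ring B acid is already attached to O1 as an aryl ester. The alternative cut at O1–C2 would need a diketone and an acid-mediated dehydration. Here the ring closes and the double bond forms in one neutral thermal event, with only triphenylphosphine oxide lost. The forward step must favour olefination of the ester carbonyl over transfer of the aroyl group to carbon.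

Ylide 11 comes from phosphonium bromide 10 by loss of HBr, and 10 from phenacyl bromide 8 and triphenylphosphine 9 by cutting the C3–P bond. These are trivial simplifications. Their value is that 10 should be a crystalline salt, which gives a purification point just before the key step.

Bromide 8 is traced to methyl ketone 7 by cutting the C3–Br bond. The ester is put on before the bromine on purpose. A free ortho hydroxyl would make ring A more prone to nuclear bromination, would let the phenacyl bromide close to a benzofuranone, and would later force an acylation in the presence of a nucleophilic ylide carbon. With O1 already aroylated none of these can happen.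

Ester 7 is cut at the O1–C2 acyl bond into phenol 5 and 2,3,4,5-tetramethoxybenzoic acid 3, which is activated in the flask as acid chloride 6. This is the convergent junction. Each half carries its full oxygen pattern, and the forward reaction is an ordinary O-aroylation of a chelated phenol.

Phenol 5 comes from the symmetric diphenol 4 by removing one benzyl group. The two hydroxyls of 4 are equivalent, so there is no regiochemical question, only the need to stop after one alkylation.

Acid 3 is cut at the C2–C1' bond to 1,2,3,4-tetramethoxybenzene 1 through aryllithium 2. The two ring hydrogens of 1 are equivalent by symmetry and each lies ortho to a methoxy group, so metalation and carboxylation can give only the required 2,3,4,5-pattern.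

## Roads not taken

Alternative 1: Thermal condensation of a phenol with an aroylacetate (Mentzer pyrolysis). The cut removes C4–C4a and O1–C2 at once. Phloroglucinol (A1) and ethyl 3-oxo-3-(2,3,4,5-tetramethoxyphenyl)propanoate (A2) would be heated neat at about 250 °C to give 5,7-dihydroxy-2-(2,3,4,5-tetramethoxyphenyl)chromen-4-one (A3). Selective methylation of the unchelated C7 hydroxyl of A3 would then finish the synthesis.
- Merits: this is clearly the shortest road. It needs no protecting group, the symmetry of A1 removes any regiochemical question on ring A, and the final methylation is directed by the hydrogen bond that ties up the C5 hydroxyl.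
- Weak points: the conditions are severe for two electron-rich partners. The ortho-methoxy group of A2 hinders the ketone during cyclodehydration. Closure onto the ketone instead of the ester carbonyl (the coumarin mode) is a known competitor, and melts of this kind tend to give tar and difficult purification.
- Comparison: in step count Alternative 1 is better. The chosen plan offers neutral and mild ring closure, positions of all oxygens fixed from the start, and a crystalline phosphonium salt as a purification point.

Alternative 2: Ring B built last by Dötz benzannulation. The cut removes C5'–C6', C1'–C2' and C2'–C3'. The alkenyl carbene complex pentacarbonyl(1,2,3-trimethoxyprop-2-enylidene)chromium (A4) would react with 5-(benzyloxy)-2-ethynyl-7-methoxychromen-4-one (A5) and one carbonyl ligand to give 5-(benzyloxy)-2-(2-hydroxy-3,4,5-trimethoxyphenyl)-7-methoxychromen-4-one (A6). Methylation of the new phenol and debenzylation would follow.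
- Merits: the inherent regiochemistry of the benzannulation places the chromone ortho to the new phenol, as required, and the route would allow late variation of ring B.
- Weak points: A4 is an unusually electron-rich, trioxygenated carbene complex that needs its own multi-step preparation and stoichiometric chromium. A5 is an electron-poor, ynone-like alkyne and a Michael acceptor, a poor partner for this reaction. A6 is an electron-rich hydroquinone monoether that oxidises easily.
- Comparison: the route is longer and rests on two uncertain fragments, while the chosen plan obtains ring B fully oxygenated in one step from 1. Alternative 2 has nothing to set against this for a single target.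

Alternative 3: O1 introduced last. The cut removes O1–C2 and O1–C8a. Hydroxide in a wet dipolar aprotic solvent would add to the ynone 1-(2,6-difluoro-4-methoxyphenyl)-3-(2,3,4,5-tetramethoxyphenyl)prop-2-yn-1-one (A7) at C2, and the diketone enolate oxygen would displace one ortho fluorine to give 5-fluoro-7-methoxy-2-(2,3,4,5-tetramethoxyphenyl)chromen-4-one (A8).
- Merits: ring A needs no protecting group, and the two fluorines are equivalent, so the closure has no regiochemical issue.
- Weak points: A8 still carries fluorine where the target has its phenol. The fluorine would have to be exchanged for oxygen by a second nucleophilic aromatic substitution on a chromone that hydroxide can open at C2. A7 requires a ring B alkyne that takes several steps from 1, and hydroxide may attack the fluorinated ring of A7 before it adds to the triple bond.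
- Comparison: the overall length would be similar to or greater than the chosen plan. Alternative 3 does have the more convergent carbon–carbon assembly. The chosen plan ends with a hydrogenolysis, not a substitution on a base-sensitive ring, and keeps the aroyl group to one commercial precursor.

Key step: step 7

Assumption: ylide 11 is expected to be stable enough at 0 °C to be handled as a crude solid. If part of it closes during work-up, the material formed is 12 and nothing is lost.

## Route

Step 1
Reactants: 1 1,2,3,4-tetramethoxybenzene
Product: 3 2,3,4,5-tetramethoxybenzoic acid, via aryllithium 2 (not isolated)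
Conditions: n-BuLi, TMEDA, THF, 0 °C to rt; then CO2, −78 °C to rt; aq. HCl
Reagents that add atoms: carbon dioxide, O=C=O
Why: Directed ortho-metalation followed by carboxylation. The two ring hydrogens of 1 are equivalent and each is ortho to a methoxy group, so monolithiation and trapping of 2 with CO2 should give only the 2,3,4,5-substituted acid.

Step 2
Reactants: 4 1-(2,6-dihydroxy-4-methoxyphenyl)ethanone (2',6'-dihydroxy-4'-methoxyacetophenone)
Product: 5 1-[2-(benzyloxy)-6-hydroxy-4-methoxyphenyl]ethanone
Conditions: BnBr (1.0 equiv), K2CO3, acetone, reflux
Reagents that add atoms: benzyl bromide, BrCc1ccccc1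
Why: Williamson ether synthesis on a symmetric diphenol. After the first alkylation the remaining hydroxyl is locked in a hydrogen bond to the ketone and is much less nucleophilic, so one equivalent of halide should stop at the mono-ether.

Step 3
Reactants: 3 2,3,4,5-tetramethoxybenzoic acid; 5 1-[2-(benzyloxy)-6-hydroxy-4-methoxyphenyl]ethanone
Product: 7 2-acetyl-3-(benzyloxy)-5-methoxyphenyl 2,3,4,5-tetramethoxybenzoate, via acid chloride 6 (not isolated)
Conditions: (COCl)2 (1.05 equiv), cat. DMF, CH2Cl2, 0 °C to rt; then 5, pyridine, cat. DMAP, 0 °C to rt
Reagents that add atoms: none
Why: Acid chloride formation under DMF catalysis, then DMAP-catalysed O-aroylation of the chelated phenol, the same esterification that opens a Baker–Venkataraman sequence. Pyridine is too weak a base to enolise the ketone, so no acyl migration is expected.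

Step 4
Reactants: 7 2-acetyl-3-(benzyloxy)-5-methoxyphenyl 2,3,4,5-tetramethoxybenzoate
Product: 8 3-(benzyloxy)-2-(bromoacetyl)-5-methoxyphenyl 2,3,4,5-tetramethoxybenzoate
Conditions: CuBr2 (2.1 equiv), EtOAc/CHCl3 (1:1), reflux
Reagents that add atoms: copper dibromide, Br[Cu]Br
Why: Heterogeneous alpha-bromination of an aryl methyl ketone with CuBr2, which acts through the enol and is selective for the side chain. With O1 acylated, ring A is less activated than a free phenol, and no ortho hydroxyl is left to close onto the bromide.

Step 5
Reactants: 8 3-(benzyloxy)-2-(bromoacetyl)-5-methoxyphenyl 2,3,4,5-tetramethoxybenzoate; 9 triphenylphosphine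
Product: 10 {2-[2-(benzyloxy)-4-methoxy-6-(2,3,4,5-tetramethoxybenzoyloxy)phenyl]-2-oxoethyl}triphenylphosphonium bromide
Conditions: PPh3 (1.05 equiv), toluene, rt to 50 °C; salt collected by filtration
Reagents that add atoms: none
Why: SN2 quaternisation of the phosphine by a primary alpha-bromo ketone. The salt should precipitate from toluene and so be freed of neutral impurities.

Step 6
Reactants: 10 {2-[2-(benzyloxy)-4-methoxy-6-(2,3,4,5-tetramethoxybenzoyloxy)phenyl]-2-oxoethyl}triphenylphosphonium bromide
Product: 11 3-(benzyloxy)-5-methoxy-2-[(triphenylphosphoranylidene)acetyl]phenyl 2,3,4,5-tetramethoxybenzoate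
Conditions: aq. Na2CO3, CH2Cl2, 0 °C; organic layer dried and concentrated cold; used crude
Reagents that add atoms: none
Why: Deprotonation of a phenacylphosphonium salt, whose CH2 is strongly acidified by the ketone and the phosphonium group, gives the keto-stabilised ylide. Cold two-phase carbonate should leave the aryl ester unhydrolysed.

Step 7
Reactants: 11 3-(benzyloxy)-5-methoxy-2-[(triphenylphosphoranylidene)acetyl]phenyl 2,3,4,5-tetramethoxybenzoate
Product: 12 5-(benzyloxy)-7-methoxy-2-(2,3,4,5-tetramethoxyphenyl)chromen-4-one
Conditions: toluene, reflux, N2
Reagents that add atoms: none
Why: Intramolecular Wittig olefination of an ester carbonyl: the ylide carbon (C3) adds to the carbonyl carbon of the neighbouring aryl benzoate (C2), the betaine closes to an oxaphosphetane, and cycloreversion expels Ph3PO and leaves the C2=C3 bond. The closest known reaction type is the formation of chromones and flavones from 2-acyloxyphenacylidene phosphoranes. Ring C closes in a 6-exo-trig mode, with C3 attacking an ester C=O whose oxygen stays outside the new ring, and the elimination then places the double bond inside the ring. No stereocentre is formed. The step needs olefination to win over acyl transfer, in which the tetrahedral intermediate would expel the ring A aryloxide and leave an inert C-aroylated ylide; base-free conditions in a non-polar solvent disfavour that charge-separated pathway, and formation of the strong P–O bond drives collapse through the oxaphosphetane. Esters are normally inert to stabilised ylides and this one is further deactivated by its 2- and 4-methoxy groups, but it is a phenolic ester held ortho to the ylide, so the high effective molarity should allow thermal closure. The benzyl ether and all methyl ethers see only heat in a neutral medium.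

Step 8
Reactants: 12 5-(benzyloxy)-7-methoxy-2-(2,3,4,5-tetramethoxyphenyl)chromen-4-one
Product: 13 5-hydroxy-7-methoxy-2-(2,3,4,5-tetramethoxyphenyl)chromen-4-one
Conditions: H2 (1 atm), 10% Pd/C, EtOAc/MeOH (1:1), rt; stopped when 12 is consumed
Reagents that add atoms: none
Why: Catalytic hydrogenolysis of an aryl benzyl ether. The methyl ethers are inert and the pyranone double bond is reduced only slowly at atmospheric pressure, so the free C5 phenol, stabilised by its hydrogen bond to the C4 carbonyl, should be released cleanly.

## Compound list

1 | 1,2,3,4-tetramethoxybenzene | COc1ccc(OC)c(OC)c1OC | starting material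
2 | 2,3,4,5-tetramethoxyphenyllithium | [Li]c1cc(OC)c(OC)c(OC)c1OC | intermediate
3 | 2,3,4,5-tetramethoxybenzoic acid | COc1cc(C(=O)O)c(OC)c(OC)c1OC | intermediate
4 | 1-(2,6-dihydroxy-4-methoxyphenyl)ethanone | CC(=O)c1c(O)cc(OC)cc1O | starting material
5 | 1-[2-(benzyloxy)-6-hydroxy-4-methoxyphenyl]ethanone | CC(=O)c1c(O)cc(OC)cc1OCc1ccccc1 | intermediate
6 | 2,3,4,5-tetramethoxybenzoyl chloride | COc1cc(C(=O)Cl)c(OC)c(OC)c1OC | intermediate
7 | 2-acetyl-3-(benzyloxy)-5-methoxyphenyl 2,3,4,5-tetramethoxybenzoate | CC(=O)c1c(OCc2ccccc2)cc(OC)cc1OC(=O)c1cc(OC)c(OC)c(OC)c1OC | intermediate
8 | 3-(benzyloxy)-2-(bromoacetyl)-5-methoxyphenyl 2,3,4,5-tetramethoxybenzoate | COc1cc(OCc2ccccc2)c(C(=O)CBr)c(OC(=O)c2cc(OC)c(OC)c(OC)c2OC)c1 | intermediate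
9 | triphenylphosphine | c1ccc(P(c2ccccc2)c2ccccc2)cc1 | starting material
10 | {2-[2-(benzyloxy)-4-methoxy-6-(2,3,4,5-tetramethoxybenzoyloxy)phenyl]-2-oxoethyl}triphenylphosphonium bromide | [Br-].COc1cc(OCc2ccccc2)c(C(=O)C[P+](c2ccccc2)(c2ccccc2)c2ccccc2)c(OC(=O)c2cc(OC)c(OC)c(OC)c2OC)c1 | intermediate
11 | 3-(benzyloxy)-5-methoxy-2-[(triphenylphosphoranylidene)acetyl]phenyl 2,3,4,5-tetramethoxybenzoate | COc1cc(OCc2ccccc2)c(C(=O)C=P(c2ccccc2)(c2ccccc2)c2ccccc2)c(OC(=O)c2cc(OC)c(OC)c(OC)c2OC)c1 | intermediate
12 | 5-(benzyloxy)-7-methoxy-2-(2,3,4,5-tetramethoxyphenyl)chromen-4-one | COc1cc(OCc2ccccc2)c2c(=O)cc(-c3cc(OC)c(OC)c(OC)c3OC)oc2c1 | intermediate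
13 | 5-hydroxy-7-methoxy-2-(2,3,4,5-tetramethoxyphenyl)chromen-4-one | COc1cc(O)c2c(=O)cc(-c3cc(OC)c(OC)c(OC)c3OC)oc2c1 | target

## Step count and risks

Total step count: 8. Longest linear sequence: 7 steps (steps 1, 3, 4, 5, 6, 7, 8 from 1; equally steps 2 to 8 from 4).

Least certain steps:

Step 7 (key step). The most likely failure is acyl transfer in place of olefination. The tetrahedral intermediate may expel the ring A aryloxide, which moves the aroyl group to carbon and leaves a doubly stabilised ylide that cannot close. The closure may also simply be slow, because the ester carbonyl is shielded by its ortho-methoxy group and made less electrophilic by the para-methoxy group. The fallback leaves the ylide chemistry and closes ring C at O1–C2. It sets out from ester 7. Baker–Venkataraman rearrangement (KOH, pyridine, 50 °C) would give 1-[2-(benzyloxy)-6-hydroxy-4-methoxyphenyl]-3-(2,3,4,5-tetramethoxyphenyl)propane-1,3-dione F1. Cyclodehydration of F1 with catalytic p-TsOH in toluene under reflux would give 12, where the route is rejoined.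

Step 4. Nuclear bromination of ring A at the positions flanked by two oxygens may compete with side-chain bromination. Double bromination of the methyl group and acid-induced loss of the benzyl group by the HBr formed are lesser concerns. The fallback separates enolisation from halogenation. Starting from 7, soft enolisation (TMSOTf, Et3N, CH2Cl2, 0 °C) would give the silyl enol ether 3-(benzyloxy)-5-methoxy-2-[1-(trimethylsilyloxy)ethenyl]phenyl 2,3,4,5-tetramethoxybenzoate F2. Treatment of F2 with N-bromosuccinimide in THF at −78 °C would deliver bromine to the enol carbon only and return the route to 8.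

Step 2. Over-alkylation to the bis-ether together with unreacted diphenol would lower the material throughput and complicate separation. The fallback replaces selective protection by selective deprotection. Starting from 4, exhaustive benzylation (excess BnBr, K2CO3, DMF, 60 °C) would give 1-[2,6-bis(benzyloxy)-4-methoxyphenyl]ethanone F3. Chelation-directed removal of one ortho benzyl group with MgBr2·OEt2 in toluene/Et2O under reflux stops after one cleavage, because the magnesium phenoxide formed deactivates the carbonyl towards a second chelation, and returns the route to 5.

Step 8. Saturation of the C2=C3 bond may begin before the hindered peri benzyl ether is fully cleaved. The fallback is non-reductive. Starting from 12, BCl3 in CH2Cl2 at −78 °C, directed by chelation between the C4 carbonyl and the C5 oxygen, would cleave the benzyl ether selectively and give 13 directly. No new compound is formed on the way.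

## Further compounds

F1 | step 7 | 1-[2-(benzyloxy)-6-hydroxy-4-methoxyphenyl]-3-(2,3,4,5-tetramethoxyphenyl)propane-1,3-dione | COc1cc(O)c(C(=O)CC(=O)c2cc(OC)c(OC)c(OC)c2OC)c(OCc2ccccc2)c1
F2 | step 4 | 3-(benzyloxy)-5-methoxy-2-[1-(trimethylsilyloxy)ethenyl]phenyl 2,3,4,5-tetramethoxybenzoate | COc1cc(OCc2ccccc2)c(C(=C)O[Si](C)(C)C)c(OC(=O)c2cc(OC)c(OC)c(OC)c2OC)c1
F3 | step 2 | 1-[2,6-bis(benzyloxy)-4-methoxyphenyl]ethanone | CC(=O)c1c(OCc2ccccc2)cc(OC)cc1OCc1ccccc1
F0 | step 8 | none | none
A1 | alternative 1 | phloroglucinol | Oc1cc(O)cc(O)c1
A2 | alternative 1 | ethyl 3-oxo-3-(2,3,4,5-tetramethoxyphenyl)propanoate | CCOC(=O)CC(=O)c1cc(OC)c(OC)c(OC)c1OC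
A3 | alternative 1 | 5,7-dihydroxy-2-(2,3,4,5-tetramethoxyphenyl)chromen-4-one | Oc1cc(O)c2c(=O)cc(-c3cc(OC)c(OC)c(OC)c3OC)oc2c1
A4 | alternative 2 | pentacarbonyl(1,2,3-trimethoxyprop-2-enylidene)chromium | COC=C(OC)C(OC)=[Cr](=C=O)(=C=O)(=C=O)(=C=O)=C=O
A5 | alternative 2 | 5-(benzyloxy)-2-ethynyl-7-methoxychromen-4-one | COc1cc(OCc2ccccc2)c2c(=O)cc(C#C)oc2c1
A6 | alternative 2 | 5-(benzyloxy)-2-(2-hydroxy-3,4,5-trimethoxyphenyl)-7-methoxychromen-4-one | COc1cc(OCc2ccccc2)c2c(=O)cc(-c3cc(OC)c(OC)c(OC)c3O)oc2c1
A7 | alternative 3 | 1-(2,6-difluoro-4-methoxyphenyl)-3-(2,3,4,5-tetramethoxyphenyl)prop-2-yn-1-one | COc1cc(F)c(C(=O)C#Cc2cc(OC)c(OC)c(OC)c2OC)c(F)c1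
A8 | alternative 3 | 5-fluoro-7-methoxy-2-(2,3,4,5-tetramethoxyphenyl)chromen-4-one | COc1cc(F)c2c(=O)cc(-c3cc(OC)c(OC)c(OC)c3OC)oc2c1
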